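**Plan**

1. Retrosynthesis: the acetate, the carbinol under it (from a ketone) and a ketal on the bridged ketone are adjusted last. The keto lactone is then cut at both ring bonds of its CH2–CH2 unit and at the lactone acyl–O bond, giving an open-chain γ-keto methylmalonate plus phenyl vinyl sulfone as an ethylene equivalent.
2. Enabling feature: in the 6-oxabicyclo[3.2.1]octanone the CH2–CH2 bridge of the cyclohexane ring is flanked by the tertiary C(Me)–O lactone carbon and by the acetoxy carbon. The first is a methyl-ketone carbon; the second is one ester of a prochiral malonate at the quaternary C(Me), whose other ester is the lactone carbonyl. Both new bonds therefore go to carbonyl carbons.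
3. The keto malonate comes from an iridium-catalysed allylic alkylation and a Wacker oxidation; the allylic carbonate comes from cross-metathesis of a butenyl group on the bridged ketone.
4. The bicyclo[3.2.1]octanone (rings C and D) comes from (+)-nopinone by α-alkylation, cyclobutane cleavage, ene chlorination and intramolecular enolate alkylation.
5. Forward order: rings C and D, then the chain, then the lactone ring and ring A together, then carbinol, acetate and release of the ketone.
6. Stereochemistry (ent-kaurane locants): C-13 from nopinone, C-8 forced by the bridge; C-5 by the iridium ligand; C-10 by Felkin–Anh addition and C-4 by geometric desymmetrisation of the malonate in the key step; C-3 by hydride delivery anti to the axial side chain.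

Key step: step 9

Remark on the chemistry: locants C-1 to C-20 in the text are ent-kaurane locants (C-3 acetoxy carbon, C-4 quaternary carbon, C-5 ring CH carrying the two-carbon tether, C-10 lactone carbinol carbon, C-8 and C-13 bridgeheads, C-9 ketone). The phosphoramidite antipode in step 7 is assumed to be the one that gives the 3R allylic centre; both antipodes are available.

**Route**

Step 1
Reactants: 1 (+)-nopinone; 2 4-iodobut-1-ene
Product: 3 trans-3-(but-3-enyl)nopinone
Conditions: LiN(iPr)2, THF, −78 °C; then 2, DMPU, −78 → 0 °C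
Reagents that add atoms: none
Why: Kinetic enolate alkylation, in which only C-3 of nopinone can be enolised (the other α-carbon is a bridgehead) and the iodide should enter anti to the gem-dimethyl bridge; this centre is erased in step 4, so its configuration is immaterial.

Step 2
Reactants: 3 trans-3-(but-3-enyl)nopinone
Product: 5 (4R)-2-(but-3-enyl)-4-isopropenylcyclohexanone (C-2 epimers), via enol acetate 4 (not isolated)
Conditions: BF3·OEt2, Zn(OAc)2, Ac2O, 0 °C → rt; then K2CO3, MeOH, rt
Reagents that add atoms: none
Why: Lewis-acid-mediated cleavage of the strained cyclobutane of a pinane ketone, captured as the enol acetate while the tertiary cation loses a proton to give the isopropenyl group, followed by methanolysis of the enol acetate; the former bridgehead C-5 of nopinone is not touched and becomes the ring stereocentre that carries the isopropenyl group.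

Step 3
Reactants: 5 (4R)-2-(but-3-enyl)-4-isopropenylcyclohexanone
Product: 6 (4R)-2-(but-3-enyl)-4-(3-chloroprop-1-en-2-yl)cyclohexanone (C-2 epimers)
Conditions: Ca(OCl)2, CO2 (solid), CH2Cl2/H2O, 0 °C
Reagents that add atoms: calcium hypochlorite, [Ca+2].[O-]Cl.[O-]Cl
Why: Ene-type allylic chlorination by HOCl made in the flask, which turns an isopropenyl group into a 2-(chloromethyl)vinyl group and should prefer the electron-richer 1,1-disubstituted alkene over the monosubstituted butenyl alkene; no stereocentre is touched.

Step 4
Reactants: 6 (4R)-2-(but-3-enyl)-4-(3-chloroprop-1-en-2-yl)cyclohexanone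
Product: 7 (1S,5R)-1-(but-3-enyl)-6-methylidenebicyclo[3.2.1]octan-2-one
Conditions: KOtBu, t-BuOH/THF, 0 °C → rt
Reagents that add atoms: none
Why: Intramolecular enolate alkylation (5-exo-tet) under equilibrating conditions through the more substituted enolate, in which the allylic chloride on the ring stereocentre can reach the enolate carbon across one face only, so the quaternary bridgehead is set by that centre (attack at either terminus of the allyl unit gives the same product).

Step 5
Reactants: 7 (1S,5R)-1-(but-3-enyl)-6-methylidenebicyclo[3.2.1]octan-2-one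
Product: 8 ethylene ketal of 7
Conditions: Me3SiOCH2CH2OSiMe3, Me3SiOTf (cat.), CH2Cl2, −78 → −20 °C
Reagents that add atoms: 1,2-bis(trimethylsilyloxy)ethane, C[Si](C)(C)OCCO[Si](C)(C)C
Why: Aprotic low-temperature dioxolane formation by silyl transfer masks the only ketone, so that the later methyl ketone and the ring A ketone can be addressed alone, and should leave the exocyclic alkene in place.

Step 6
Reactants: 8 ethylene ketal of 7; 9 allyl methyl carbonate
Product: 10 (E)-allylic methyl carbonate
Conditions: second-generation Hoveyda–Grubbs catalyst (cat.), 9 (excess), CH2Cl2, 40 °C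
Reagents that add atoms: none
Why: Olefin cross-metathesis of the monosubstituted butenyl alkene with excess allyl carbonate should give mainly the E allylic carbonate, since the hindered 1,1-disubstituted exocyclic alkene is a poor partner and ring closure onto it would need a bridgehead alkene.

Step 7
Reactants: 10 (E)-allylic methyl carbonate; 11 dimethyl methylmalonate
Product: 12 branched (3R)-allyl methylmalonate
Conditions: 11, NaH, THF; [Ir(cod)Cl]2 (cat.), BINOL-derived phosphoramidite with a bis(1-phenylethyl)amino group (one antipode), 1,5,7-triazabicyclo[4.4.0]dec-5-ene (cat.), THF, rt → 50 °C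
Reagents that add atoms: none
Why: Iridium-catalysed asymmetric allylic alkylation, in which the malonate attacks the substituted terminus of the allyl–iridium intermediate to give the branched product and the chiral ligand alone fixes the new allylic stereocentre, independently of the remote bicycle.

Step 8
Reactants: 12 branched (3R)-allyl methylmalonate
Product: 13 γ-keto methylmalonate
Conditions: Pd(Quinox)Cl2 (cat.), AgSbF6 (cat.), aq. t-BuOOH, CH2Cl2, 0 °C → rt
Reagents that add atoms: tert-butyl hydroperoxide, CC(C)(C)OO
Why: Tsuji–Wacker-type oxidation by divalent palladium, in which Markovnikov oxypalladation of the monosubstituted alkene gives the methyl ketone while the 1,1-disubstituted exocyclic alkene reacts much more slowly; the near-neutral peroxide conditions are chosen to spare the ketal and the α-stereocentre (its descriptor becomes S by the priority rules only).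

Step 9
Reactants: 13 γ-keto methylmalonate; 14 phenyl vinyl sulfone
Product: 17 bicyclic keto lactone, via hydroxy sulfone diester 15 (not isolated), via keto sulfone lactone 16 (not isolated)
Conditions: SmI2, HMPA, THF, −78 °C → rt, no proton source; then MeOH, SmI2, −78 °C
Reagents that add atoms: none
Why: Proposed new method: SmI2–HMPA reduces the methyl ketone to a ketyl radical that adds to the β-carbon of the vinyl sulfone (first new bond, CH2 to C-10), a second electron gives an α-sulfonyl organosamarium, the tertiary samarium alkoxide closes the γ-lactone on one malonate ester (5-exo-trig O-acylation) and the carbanion closes the cyclohexanone on the other carbonyl (6-exo-trig Dieckmann-type C-acylation, second new bond, CH2 to C-3), after which SmI2/MeOH cleaves the β-keto sulfone and removes the sulfonyl helper. The closest known reaction types are the SmI2-mediated reductive coupling of ketones with acrylates to γ-lactones, sequenced ketyl–olefin coupling followed by nucleophilic acyl substitution of the organosamarium, and the SmI2 reduction of α-sulfonyl ketones. C-10 is set under Felkin–Anh control: the bulky C(Me)(CO2Me)2 group lies anti to the incoming alkene and HMPA-saturated samarium should not chelate the esters, which puts the new CH2 cis to the side chain on the future lactone ring. C-4 is fixed by geometry and stereoconvergently: whichever of the two diastereotopic esters lactonises first, the carbanion can reach only the carbonyl on its own face (the free ester, or the lactone carbonyl followed by acyl transfer to the freed alkoxide), so both lactone diastereomers should drain into the same product. The step needs the ketone to be reduced before the vinyl sulfone and the ketyl to add faster than it fragments or is protonated; the excess of electron-poor acceptor, the absence of a proton source in the first stage and the low temperature are meant to secure this.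

Step 10
Reactants: 17 bicyclic keto lactone
Product: 18 axial (2S) alcohol
Conditions: LiBH(s-Bu)3, THF, −78 °C; aq. NH4Cl
Reagents that add atoms: none
Why: Bulky hydride reduction, in which the face of the ring A ketone anti to the lactone is screened by the axial two-carbon side chain on the one-carbon bridge, so hydride should enter from the lactone side and give the axial alcohol syn to that chain; the hindered lactone should survive at low temperature.

Step 11
Reactants: 18 axial (2S) alcohol
Product: 19 acetate ketal
Conditions: Ac2O, Et3N, DMAP (cat.), CH2Cl2, rt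
Reagents that add atoms: acetic anhydride, CC(=O)OC(C)=O
Why: DMAP-catalysed acylation of a secondary alcohol, with no change at any stereocentre.

Step 12
Reactants: 19 acetate ketal
Product: 20 target
Conditions: pyridinium p-toluenesulfonate (cat.), acetone/H2O, 50 °C
Reagents that add atoms: water, O
Why: Mild acid-catalysed ketal hydrolysis releases the bridged ketone under conditions chosen so that the acetate, the lactone and the exocyclic alkene should survive.

**Compound list**

1 | (1R,5S)-6,6-dimethylbicyclo[3.1.1]heptan-2-one, (+)-nopinone | O=C1CC[C@H]2C[C@@H]1C2(C)C | starting material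
2 | 4-iodobut-1-ene | C=CCCI | starting material
3 | (1R,3S,5S)-3-(but-3-en-1-yl)-6,6-dimethylbicyclo[3.1.1]heptan-2-one (butenyl anti to the gem-dimethyl bridge) | O=C1[C@@H](CCC=C)C[C@H]2C[C@@H]1C2(C)C | intermediate
4 | (4R)-6-(but-3-en-1-yl)-4-(prop-1-en-2-yl)cyclohex-1-en-1-yl acetate (C-6 not defined) | CC(=O)OC1=CC[C@@H](C(C)=C)CC1CCC=C | intermediate (not isolated)
5 | (4R)-2-(but-3-en-1-yl)-4-(prop-1-en-2-yl)cyclohexan-1-one (C-2 epimers) | C=CCCC1C[C@H](C(C)=C)CCC1=O | intermediate
6 | (4R)-2-(but-3-en-1-yl)-4-(3-chloroprop-1-en-2-yl)cyclohexan-1-one (C-2 epimers) | C=CCCC1C[C@H](C(CCl)=C)CCC1=O | intermediate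
7 | (1S,5R)-1-(but-3-en-1-yl)-6-methylidenebicyclo[3.2.1]octan-2-one | C=C1C[C@]2(CCC=C)C[C@H]1CCC2=O | intermediate
8 | (1S,5R)-1-(but-3-en-1-yl)-6-methylidenespiro[bicyclo[3.2.1]octane-2,2'-[1,3]dioxolane] | C=C1C[C@]2(CCC=C)C[C@H]1CCC23OCCO3 | intermediate
9 | methyl prop-2-en-1-yl carbonate (allyl methyl carbonate) | C=CCOC(=O)OC | starting material
10 | methyl (2E)-5-[(1S,5R)-6-methylidenespiro[bicyclo[3.2.1]octane-2,2'-[1,3]dioxolan]-1-yl]pent-2-en-1-yl carbonate | C=C1C[C@]2(CC/C=C/COC(=O)OC)C[C@H]1CCC23OCCO3 | intermediate
11 | dimethyl 2-methylpropanedioate | COC(=O)C(C)C(=O)OC | starting material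
12 | dimethyl 2-methyl-2-{(3R)-5-[(1S,5R)-6-methylidenespiro[bicyclo[3.2.1]octane-2,2'-[1,3]dioxolan]-1-yl]pent-1-en-3-yl}propanedioate | C=C1C[C@]2(CC[C@H](C=C)C(C)(C(=O)OC)C(=O)OC)C[C@H]1CCC23OCCO3 | intermediate
13 | dimethyl 2-methyl-2-{(3S)-5-[(1S,5R)-6-methylidenespiro[bicyclo[3.2.1]octane-2,2'-[1,3]dioxolan]-1-yl]-2-oxopentan-3-yl}propanedioate | C=C1C[C@]2(CC[C@H](C(C)=O)C(C)(C(=O)OC)C(=O)OC)C[C@H]1CCC23OCCO3 | intermediate
14 | ethenylsulfonylbenzene (phenyl vinyl sulfone) | C=CS(=O)(=O)c1ccccc1 | starting material
15 | dimethyl 2-{(3S,4S)-4-hydroxy-4-methyl-1-[(1S,5R)-6-methylidenespiro[bicyclo[3.2.1]octane-2,2'-[1,3]dioxolan]-1-yl]-6-(phenylsulfonyl)hexan-3-yl}-2-methylpropanedioate (present as its samarium alkoxide and α-sulfonyl organosamarium; drawn neutral) | C=C1C[C@]2(CC[C@@H](C(C)(C(=O)OC)C(=O)OC)[C@@](C)(O)CCS(=O)(=O)c3ccccc3)C[C@H]1CCC24OCCO4 | intermediate (not isolated)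
16 | (1S,5S,8S)-1,5-dimethyl-8-{2-[(1S,5R)-6-methylidenespiro[bicyclo[3.2.1]octane-2,2'-[1,3]dioxolan]-1-yl]ethyl}-3-(phenylsulfonyl)-6-oxabicyclo[3.2.1]octane-2,7-dione (C-3 not defined) | C=C1C[C@]2(CC[C@H]3[C@]4(C)C(=O)O[C@@]3(C)CC(S(=O)(=O)c5ccccc5)C4=O)C[C@H]1CCC26OCCO6 | intermediate (not isolated)
17 | (1S,5S,8S)-1,5-dimethyl-8-{2-[(1S,5R)-6-methylidenespiro[bicyclo[3.2.1]octane-2,2'-[1,3]dioxolan]-1-yl]ethyl}-6-oxabicyclo[3.2.1]octane-2,7-dione | C=C1C[C@]2(CC[C@H]3[C@]4(C)C(=O)O[C@@]3(C)CCC4=O)C[C@H]1CCC25OCCO5 | intermediate
18 | (1S,2S,5S,8S)-2-hydroxy-1,5-dimethyl-8-{2-[(1S,5R)-6-methylidenespiro[bicyclo[3.2.1]octane-2,2'-[1,3]dioxolan]-1-yl]ethyl}-6-oxabicyclo[3.2.1]octan-7-one | C=C1C[C@]2(CC[C@H]3[C@]4(C)C(=O)O[C@@]3(C)CC[C@@H]4O)C[C@H]1CCC25OCCO5 | intermediate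
19 | (1S,2S,5S,8S)-1,5-dimethyl-8-{2-[(1S,5R)-6-methylidenespiro[bicyclo[3.2.1]octane-2,2'-[1,3]dioxolan]-1-yl]ethyl}-7-oxo-6-oxabicyclo[3.2.1]octan-2-yl acetate | C=C1C[C@]2(CC[C@H]3[C@]4(C)C(=O)O[C@@]3(C)CC[C@@H]4OC(C)=O)C[C@H]1CCC25OCCO5 | intermediate
20 | (1S,2S,5S,8S)-1,5-dimethyl-8-{2-[(1S,5R)-6-methylidene-2-oxobicyclo[3.2.1]octan-1-yl]ethyl}-7-oxo-6-oxabicyclo[3.2.1]octan-2-yl acetate | C=C1C[C@]2(CC[C@H]3[C@]4(C)C(=O)O[C@@]3(C)CC[C@@H]4OC(C)=O)C[C@H]1CCC2=O | target

**Step count and risks**

Total step count: 12. Longest linear sequence: 12 steps (1 → 20).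

Steps most likely to fail:

1. Step 9. The vinyl sulfone may be reduced before the ketone, the ketyl may fragment at the bond to the malonate carbon, samarium may chelate an ester and reverse the facial selectivity at C-10, or the carbanion may be protonated before C-acylation. Fallback from 13 back to 17, making the two bonds in separate known operations: addition of CH2=CHMgBr/CeCl3 (THF, −78 °C → rt, Felkin–Anh, non-chelating) to the methyl ketone of 13 with lactonisation of the tertiary alkoxide in the flask should give the vinyl lactone ester methyl (3S,4S,5S)-5-ethenyl-3,5-dimethyl-4-{2-[(1S,5R)-6-methylidenespiro[bicyclo[3.2.1]octane-2,2'-[1,3]dioxolan]-1-yl]ethyl}-2-oxooxolane-3-carboxylate F1, together with its (3R) epimer F2 (lactone closed on the other ester). F2 is returned to F1 by NaOMe/MeOH equilibration through the open hydroxy diester. Anti-Markovnikov hydroboration of the monosubstituted vinyl group of F1 with disiamylborane and NaBO3 oxidation gives the primary alcohol F3, PPh3/I2/imidazole gives the iodide F4, and SmI2 with catalytic Fe(dbm)3 (alkylsamarium formation and intramolecular nucleophilic acyl substitution at the cis ester) closes the cyclohexanone to give 17.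

2. Step 4. Alkylation may run through the less substituted enolate, or on oxygen, and give an isomeric bicycle. Fallback from 6 back to 7: 6 is converted under thermodynamic conditions (Me3SiCl, NaI, Et3N, MeCN) into the more substituted silyl enol ether {[(4R)-2-(but-3-en-1-yl)-4-(3-chloroprop-1-en-2-yl)cyclohex-1-en-1-yl]oxy}trimethylsilane F5, which is purified. MeLi in THF then releases the lithium enolate at the substituted α-carbon only; without a proton source it cannot equilibrate, and it closes onto the allylic chloride to give 7.

3. Step 7. The tertiary malonate may react slowly or give poor branched selectivity. Fallback from 10 back to 12: the same iridium-catalysed alkylation is run with sodium dimethyl malonate to give dimethyl 2-{(3R)-5-[(1S,5R)-6-methylidenespiro[bicyclo[3.2.1]octane-2,2'-[1,3]dioxolan]-1-yl]pent-1-en-3-yl}propanedioate F6, and the quaternary carbon is then completed by C-methylation (NaH, MeI, THF) to give 12.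

Further compounds
F1 | step 9 | methyl (3S,4S,5S)-5-ethenyl-3,5-dimethyl-4-{2-[(1S,5R)-6-methylidenespiro[bicyclo[3.2.1]octane-2,2'-[1,3]dioxolan]-1-yl]ethyl}-2-oxooxolane-3-carboxylate | C=C1C[C@]2(CC[C@H]3[C@@](C)(C(=O)OC)C(=O)O[C@@]3(C)C=C)C[C@H]1CCC25OCCO5
F2 | step 9 | methyl (3R,4S,5S)-5-ethenyl-3,5-dimethyl-4-{2-[(1S,5R)-6-methylidenespiro[bicyclo[3.2.1]octane-2,2'-[1,3]dioxolan]-1-yl]ethyl}-2-oxooxolane-3-carboxylate | C=C1C[C@]2(CC[C@H]3[C@](C)(C(=O)OC)C(=O)O[C@@]3(C)C=C)C[C@H]1CCC25OCCO5
F3 | step 9 | methyl (3S,4S,5S)-5-(2-hydroxyethyl)-3,5-dimethyl-4-{2-[(1S,5R)-6-methylidenespiro[bicyclo[3.2.1]octane-2,2'-[1,3]dioxolan]-1-yl]ethyl}-2-oxooxolane-3-carboxylate | C=C1C[C@]2(CC[C@H]3[C@@](C)(C(=O)OC)C(=O)O[C@@]3(C)CCO)C[C@H]1CCC25OCCO5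
F4 | step 9 | methyl (3S,4S,5S)-5-(2-iodoethyl)-3,5-dimethyl-4-{2-[(1S,5R)-6-methylidenespiro[bicyclo[3.2.1]octane-2,2'-[1,3]dioxolan]-1-yl]ethyl}-2-oxooxolane-3-carboxylate | C=C1C[C@]2(CC[C@H]3[C@@](C)(C(=O)OC)C(=O)O[C@@]3(C)CCI)C[C@H]1CCC25OCCO5
F5 | step 4 | {[(4R)-2-(but-3-en-1-yl)-4-(3-chloroprop-1-en-2-yl)cyclohex-1-en-1-yl]oxy}trimethylsilane | C=CCCC1=C(O[Si](C)(C)C)CC[C@@H](C(CCl)=C)C1
F6 | step 7 | dimethyl 2-{(3R)-5-[(1S,5R)-6-methylidenespiro[bicyclo[3.2.1]octane-2,2'-[1,3]dioxolan]-1-yl]pent-1-en-3-yl}propanedioate | C=C1C[C@]2(CC[C@H](C=C)C(C(=O)OC)C(=O)OC)C[C@H]1CCC23OCCO3
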